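**Retrosynthetic overview**
- Ferutinin ⇒ selective acylation of the secondary OH of the sesquiterpene diol with a silyl-protected 4-hydroxybenzoic acid (from 4-bromophenol and CO2). The C4 carbinol comes from a hydroxyl-directed anti reduction of a β-hydroxy ketone.
- Seven-membered ring (formed second) ⇒ ring-closing metathesis between an allyl group on the quaternary carbon and a methallyl ketone on the neighbouring ring carbon.
- Cyclopentane (formed first) ⇒ copper-catalysed enantioselective ring-opening conjugate coupling of a cyclopropanol (homoenolate) with an acyclic β-methyl-β-allyl enone, then in-situ aldol closure (formal [3+2]). The annulation precedes ring closure because on a preformed cycloheptadienone the same aldol would be forced to the cis-fused isomer.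
- Enone ⇒ Zr-catalysed carboalumination of pent-1-en-4-yne (Cu-catalysed allyl–alkynyl coupling) and addition to 3-methylbut-3-enal, then oxidation. Cyclopropanol ⇒ Kulinkovich reaction of methyl isobutyrate.

Assumption: the SMILES is read as drawn, i.e. the (3R,3aS,4S,8aR) enantiomer; azulene numbering is used for the bicyclic compounds.

**Route**

Step 1
Reactants: 1 allyl bromide; 2 ethynylmagnesium bromide
Product: 3 pent-1-en-4-yne
Conditions: CuCl (5 mol%), THF, 0 °C → rt; distil
Reagents that add atoms: none
Why: Cu(I)-catalysed sp–sp3 cross-coupling of an alkynyl Grignard with an allylic halide gives the skipped enyne; no stereocentre.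

Step 2
Reactants: 4 3-methylbut-3-en-1-ol
Product: 5 3-methylbut-3-enal
Conditions: Dess–Martin periodinane, NaHCO3, CH2Cl2, 0 °C; used at once as a cold solution
Reagents that add atoms: none
Why: Buffered Dess–Martin oxidation gives the β,γ-unsaturated aldehyde without base- or acid-induced migration to the conjugated isomer.

Step 3
Reactants: 3 pent-1-en-4-yne; 5 3-methylbut-3-enal
Product: 6 (E)-2,6-dimethylnona-1,5,8-trien-4-ol (racemic carbinol)
Conditions: Me3Al (2 equiv), Cp2ZrCl2 (20 mol%), CH2Cl2, 0 °C → rt; strip volatiles; n-BuLi, THF/hexane, −78 °C; then 5, −78 → 0 °C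
Reagents that add atoms: trimethylaluminium, C[Al](C)C
Why: Zr-catalysed syn-carboalumination (Negishi) puts CH3 on the internal alkyne carbon and Al on the terminus, fixing the (E)-trisubstituted alkene; the alkenylalanate then adds 1,2 to the aldehyde with retention (the carbinol centre is removed in step 4).

Step 4
Reactants: 6 (E)-2,6-dimethylnona-1,5,8-trien-4-ol
Product: 7 (E)-2,6-dimethylnona-1,5,8-trien-4-one
Conditions: activated MnO2, CH2Cl2, rt
Reagents that add atoms: none
Why: Neutral MnO2 oxidation of the allylic alcohol gives the enone without moving the β,γ-alkene into conjugation.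

Step 5
Reactants: 8 methyl 2-methylpropanoate
Product: 9 1-(propan-2-yl)cyclopropan-1-ol
Conditions: EtMgBr (2.5 equiv), Ti(OiPr)4 (20 mol%), Et2O, rt
Reagents that add atoms: ethylmagnesium bromide, CC[Mg]Br
Why: Kulinkovich cyclopropanation: the titanacyclopropane from EtMgBr acts as a 1,2-dicarbanion toward the ester.

Step 6
Reactants: 7 (E)-2,6-dimethylnona-1,5,8-trien-4-one; 9 1-(propan-2-yl)cyclopropan-1-ol
Product: 10 1-[(1R,2R,5R)-2-hydroxy-5-methyl-2-(propan-2-yl)-5-(prop-2-en-1-yl)cyclopentyl]-3-methylbut-3-en-1-one (acyl, 5-CH3 and 2-OH on one face; allyl and isopropyl on the other)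
Conditions: 9 (1.6 equiv), Et2Zn (0.8 equiv), THF, 0 °C → rt; then (CuOTf)2·C6H6 (2.5 mol%), chiral sulfonate-bearing imidazolinylidene NHC (via its Ag complex, 5 mol%), 7, THF/toluene, −30 → 0 °C, then rt 1 h; aq NH4Cl
Reagents that add atoms: none
Why: Proposed new method: the zinc cyclopropoxide opens by strain-driven β-carbon elimination to a chelated zinc homoenolate, which transmetalates to the chiral NHC–Cu and adds 1,4 to the Re face of C6 of 7, setting the quaternary centre under catalyst control. The resulting (Z)-zinc enolate closes onto the tethered isopropyl ketone through a Zn-bridged Zimmerman–Traxler chair (5-enolexo-exo-trig), so the C–O ends cis to the acyl group and isopropyl trans. A(1,3) strain places the smaller CH3, not allyl, in the slot syn to the enolate C–OZn, so the acyl group ends cis to CH3; the same isomer is the thermodynamic one for the reversible zinc aldolate. Closest known reaction types: NHC–Cu conjugate addition of dialkylzincs to β,β-disubstituted enones, conjugate addition of cyclopropanol-derived zinc homoenolates to β-monosubstituted enones, and Cu/Zn conjugate addition–aldol cyclisation.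

Step 7
Reactants: 10 (cyclopentanol above)
Product: 11 (3R,3aR,8aR)-3-hydroxy-6,8a-dimethyl-3-(propan-2-yl)-2,3,3a,5,8,8a-hexahydroazulen-4(1H)-one (trans-fused; 3-OH cis to 8a-CH3)
Conditions: Grubbs II (5 mol%), 1,4-benzoquinone (10 mol%), CH2Cl2 (3 mM), 40 °C
Reagents that add atoms: none
Why: Ring-closing metathesis of the monosubstituted and 1,1-disubstituted alkenes on trans-disposed arms closes the trans-fused cycloheptene with the trisubstituted C6=C7 alkene; no stereocentre is touched, and the enolisable C3a already has its preferred configuration (acyl trans to isopropyl, H-bonded to OH).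

Step 8
Reactants: 11 (ketol above)
Product: 12 (3R,3aS,4S,8aR)-6,8a-dimethyl-3-(propan-2-yl)-1,2,3,3a,4,5,8,8a-octahydroazulene-3,4-diol (jaeschkeanadiol)
Conditions: Me4NBH(OAc)3 (5 equiv), MeCN/AcOH 1:1, −30 → −20 °C
Reagents that add atoms: none
Why: Evans–Saksena reduction: the C3 hydroxyl binds boron and delivers hydride intramolecularly to the face of C4 syn to that oxygen, giving the 1,3-anti diol (4S, OH cis to H-3a).

Step 9
Reactants: 13 4-bromophenol
Product: 14 (4-bromophenoxy)(tert-butyl)dimethylsilane
Conditions: TBSCl, imidazole, DMF, rt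
Reagents that add atoms: tert-butyldimethylsilyl chloride, CC(C)(C)[Si](C)(C)Cl
Why: Standard phenol silylation masks the acidic OH for the lithiation and esterification.

Step 10
Reactants: 14 (4-bromophenoxy)(tert-butyl)dimethylsilane
Product: 15 4-[(tert-butyldimethylsilyl)oxy]benzoic acid
Conditions: n-BuLi, THF, −78 °C; CO2 (g); aq citric acid
Reagents that add atoms: carbon dioxide, O=C=O
Why: Bromine–lithium exchange followed by carboxylation of the aryllithium; the aryl silyl ether survives at −78 °C and a mild acidic work-up.

Step 11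
Reactants: 12 jaeschkeanadiol; 15 4-[(tert-butyldimethylsilyl)oxy]benzoic acid
Product: 16 (3R,3aS,4S,8aR)-3-hydroxy-6,8a-dimethyl-3-(propan-2-yl)-1,2,3,3a,4,5,8,8a-octahydroazulen-4-yl 4-[(tert-butyldimethylsilyl)oxy]benzoate
Conditions: 15, 2,4,6-trichlorobenzoyl chloride, Et3N, THF, rt; then 12, DMAP, toluene, 40 °C
Reagents that add atoms: none
Why: Yamaguchi esterification acylates only the secondary C4-OH (the tertiary, isopropyl-flanked C3-OH is inert) with retention at C4.

Step 12
Reactants: 16 (silyl-protected ester above)
Product: 17 ferutinin, (3R,3aS,4S,8aR)-3-hydroxy-6,8a-dimethyl-3-(propan-2-yl)-1,2,3,3a,4,5,8,8a-octahydroazulen-4-yl 4-hydroxybenzoate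
Conditions: TBAF/AcOH (1:1), THF, 0 °C
Reagents that add atoms: none
Why: Buffered fluoride cleaves the aryl silyl ether quickly without touching the benzoate ester or causing acyl migration.

**Compound list**
1 | allyl bromide | C=CCBr | starting material
2 | ethynylmagnesium bromide | C#C[Mg]Br | starting material
3 | pent-1-en-4-yne | C=CCC#C | intermediate
4 | 3-methylbut-3-en-1-ol | CC(=C)CCO | starting material
5 | 3-methylbut-3-enal | CC(=C)CC=O | intermediate
6 | (E)-2,6-dimethylnona-1,5,8-trien-4-ol (racemic) | C=CC/C(C)=C/C(O)CC(C)=C | intermediate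
7 | (E)-2,6-dimethylnona-1,5,8-trien-4-one | C=CC/C(C)=C/C(=O)CC(C)=C | intermediate
8 | methyl 2-methylpropanoate | COC(=O)C(C)C | starting material
9 | 1-(propan-2-yl)cyclopropan-1-ol | CC(C)C1(O)CC1 | intermediate
10 | 1-[(1R,2R,5R)-2-hydroxy-5-methyl-2-(propan-2-yl)-5-(prop-2-en-1-yl)cyclopentyl]-3-methylbut-3-en-1-one | C=CC[C@@]1(C)CC[C@@](O)(C(C)C)[C@@H]1C(=O)CC(C)=C | intermediate
11 | (3R,3aR,8aR)-3-hydroxy-6,8a-dimethyl-3-(propan-2-yl)-2,3,3a,5,8,8a-hexahydroazulen-4(1H)-one | CC1=CC[C@@]2(C)CC[C@@](O)(C(C)C)[C@@H]2C(=O)C1 | intermediate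
12 | (3R,3aS,4S,8aR)-6,8a-dimethyl-3-(propan-2-yl)-1,2,3,3a,4,5,8,8a-octahydroazulene-3,4-diol | CC1=CC[C@@]2(C)CC[C@@](O)(C(C)C)[C@@H]2[C@@H](O)C1 | intermediate
13 | 4-bromophenol | Oc1ccc(Br)cc1 | starting material
14 | (4-bromophenoxy)(tert-butyl)dimethylsilane | CC(C)(C)[Si](C)(C)Oc1ccc(Br)cc1 | intermediate
15 | 4-[(tert-butyldimethylsilyl)oxy]benzoic acid | CC(C)(C)[Si](C)(C)Oc1ccc(cc1)C(O)=O | intermediate
16 | (3R,3aS,4S,8aR)-3-hydroxy-6,8a-dimethyl-3-(propan-2-yl)-1,2,3,3a,4,5,8,8a-octahydroazulen-4-yl 4-[(tert-butyldimethylsilyl)oxy]benzoate | CC1=CC[C@@]2(C)CC[C@@](O)(C(C)C)[C@@H]2[C@@H](OC(=O)c2ccc(O[Si](C)(C)C(C)(C)C)cc2)C1 | intermediate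
17 | ferutinin | CC1=CC[C@@]2(C)CC[C@@](O)(C(C)C)[C@@H]2[C@@H](OC(=O)c2ccc(O)cc2)C1 | target

**Totals**
Total steps: 12. Longest linear sequence: 8 (steps 2 → 3 → 4 → 6 → 7 → 8 → 11 → 12; the branch from step 1 is equally long).

**Steps most likely to fail**
1. Step 6 (proposed annulation). Risks: a sluggish homoenolate transfer to a β,β-disubstituted acyclic enone, base-induced conjugation of the β,γ-alkene in 7, and only moderate methyl-versus-allyl discrimination in the aldol. Fallback (known chemistry): swap roles. Build the β-allyl enone that already carries the dioxolane-protected 4-methyl-3-oxopentyl chain on the β-carbon and set the quaternary centre by the established NHC–Cu conjugate addition of Me3Al to acyclic β,β-disubstituted enones. Then unmask the ketone and close the cyclopentanol in a separate intramolecular aldol.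
2. Step 3 (alkenylalanate addition to the labile, enolisable aldehyde 5). Fallback: reverse the polarity. Iodinate the alkenylalane to (E)-1-iodo-2-methylpenta-1,4-diene, convert it by Li–I exchange and DMF into the stable (E)-3-methylhexa-2,5-dienal, and add methallylmagnesium chloride to reach 6 without handling 5.
3. Step 8 (directed reduction must override the intrinsic facial bias, on a tertiary carbinol). Fallback: reduce without direction (NaBH4/CeCl3) to the C4-epimeric syn diol, then esterify with 15 under Mitsunobu conditions with inversion at C4, giving 16 directly.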